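Readings and results were generated by integration with constants of no real substance, noise included.

How strongly does the rate of making product in the dawn flask answer to its second substrate, once the conversion of starting material has reached 10%?

- apparent order in second substrate when 10% of the starting material are converted (percent change of the rate of making product for one percent more second substrate charged)

| setting | dawn | winter | flask |
|---|---|---|---|
| starting material | 34 mM | 17 mM | 34 mM |
| second substrate | 68 mM | 68 mM | 68.0 mM |
| enzyme | 3.4 µM | 3.4 µM | 3.4 µM |
| impurity | 0.51 µM | 0.51 µM | 0.51 µM |
| remark | the very flask that is asked about, followed so far | run made earlier |  |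

dawn run (percent of the starting material charged)

| time / h | product / % | starting material / % |
|---|---|---|
| 2.50 | 0.3 | 99.9 |
| 5.00 | 0.7 | 99.1 |
| 8.00 | 1.3 | 98.7 |
| 15.0 | 2.3 | 97.0 |
| 30.0 | 5.1 | 94.1 |

winter run (percent of the starting material charged)

| time / d | product / % | starting material / % |
|---|---|---|
| 0.500 | 2.2 | 97.6 |
| 1.04 | 4.5 | 95.4 |
| 1.67 | 7.4 | 92.0 |
| 2.08 | 9.1 | 90.1 |
| 2.50 | 11.2 | 88.8 |

(scatter of a reading: 0.3 percentage points)

- no earlier run changes the charge of second substrate; that part of a forecast is a guess

Climb the ladder from the fastest rung. In the dawn flask, the enzyme charged over the rate of making product gives one round of the catalyst in 3.53 min on average. The next rung is the first reading at 2.50 h, where product stands at 0.3%, so any early lag hides in the scatter of 0.3 percentage points. The top rung comes from the pace: 5.1% in 30.0 h makes 2.45 d. Call this the reach time, the time a flask needs to reach 10% conversion at the pace read. A round is far shorter than the reach time, so you may treat the catalyst as keeping pace with the charges and the rate as a steady one.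

The winter flask, with half the starting material, gives a reading of 0.865 for the order in starting material. While an order n in the second substrate holds, doubling that charge with the others fixed leaves the same amount of product to make, so it multiplies the reach time by two to the power minus n. No run varies the second substrate, so my own lean is a guess: it behaves like the starting material, with an order near 1.00 and a factor of 0.500.

The forecast differs. It gives 0.5, a factor of 0.707, and says “I take the middle value with a wide range”.

The simulation gives 1.0, twice the forecast.

    starting material + enzyme ⇌ starting complex (K = 16.0 /M, k = 3.88 × 10⁵ /M/h)
    second substrate + starting complex ⇌ ternary complex (K = 6.10 /M, k = 1.21 × 10⁶ /M/h)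
    ternary complex → enzyme + product (k = 1110 /h)
    2 enzyme ⇌ resting dimer, settled at all times (K = 1.60 × 10⁷ /M)
    enzyme + impurity → spent catalyst (k = 1.17 × 10⁷ /M/h)

At 2.50 d the dawn flask holds 71.5% of its catalyst as resting dimer, the resting state, far more than the 1.51% held as ternary complex. It reaches 10% at 2.28 d, against the reach time of 2.45 d read from its pace. With twice the rate, the flask with doubled second substrate has its reach time multiplied by 0.507, which takes the time read to 1.24 d.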